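**Retrosynthetic overview**
- Last C–C bond: Stille union of a core (E)-vinylstannane, made in the flask from the C5 ethynyl carbinol, with the bromodienamide of 2-amino-3-hydroxycyclopentenone.
- Upper amide C–N bond: copper-catalysed N-vinylation of (R,E)-4-methyloct-2-enamide with the 3-iodo epoxy-enone; the amide comes from asymmetric allylic methylation of hept-2-enyl bromide and cross-metathesis with acrylamide.
- Core stereotriad: organocatalytic desymmetrising epoxidation of a prochiral O-silyl p-quinol dienone, anti to the silyloxy group, as the first stereo-defining step.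
- Dienone: 1,2-addition of a silylacetylide to p-benzoquinone with O-silylation in the flask.
- Ring order: the six-membered carbocycle is carried from benzoquinone, the oxirane is the only ring formed (step 2), and the cyclopentenone ring is bought and arrives last with the lower chain.

Assumption: glutaconaldehyde potassium salt, triphenylphosphine dibromide, lithium (trimethylsilyl)acetylide solution and 2-amino-3-hydroxycyclopent-2-en-1-one hydrochloride are bought as catalogue items.

**Step 1**
Reactants: 1 p-benzoquinone; 2 lithium (trimethylsilyl)acetylide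
Product: 4 4-[(triethylsilyl)oxy]-4-[(trimethylsilyl)ethynyl]cyclohexa-2,5-dien-1-one, via lithium alkoxide adduct 3 (not isolated)
Conditions: 2 (1.0 equiv, 0.5 M in THF) added to 1, THF, −78 °C; then Et3SiOTf (1.2 equiv), −78 → 0 °C
Reagents that add atoms: triethylsilyl trifluoromethanesulfonate, CC[Si](CC)(CC)OS(=O)(=O)C(F)(F)F
Why: 1,2-addition of the lithium acetylide to one quinone carbonyl at low temperature gives the p-quinol alkoxide, which is O-silylated in the flask so that the tertiary oxygen later serves as the face-blocking group; the product is achiral, with a mirror plane through C1 and C4.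

**Step 2**
Reactants: 4 4-[(triethylsilyl)oxy]-4-[(trimethylsilyl)ethynyl]cyclohexa-2,5-dien-1-one
Product: 5 (1S,5S,6R)-5-[(triethylsilyl)oxy]-5-[(trimethylsilyl)ethynyl]-7-oxabicyclo[4.1.0]hept-3-en-2-one
Conditions: 9-amino(9-deoxy)epiquinine (10 mol%), CF3CO2H (20 mol%), 50% aq H2O2 (1.3 equiv), 1,4-dioxane, 30 °C
Reagents that add atoms: hydrogen peroxide, OO
Why: Proposed new method: the primary amine condenses with the dienone carbonyl to a cross-conjugated iminium ion in which the protonated quinuclidine hydrogen-bonds H2O2 and can deliver it to one π-face only, while the bulky, electronegative Et3SiO group on the quaternary carbon allows β-attack only anti to itself, so the catalyst's face preference becomes a choice between the two enantiotopic enone arms and Weitz–Scheffer closure of the β-peroxy enamine fixes C1, C6 and, by breaking the mirror plane, C5 in one operation, with wrong-arm monoepoxide removed faster as the meso bis-epoxide; the closest known reaction type is the cinchona primary-amine salt catalysed epoxidation of simple cyclic enones with H2O2, which to my knowledge has not been used to desymmetrise 4,4-disubstituted cyclohexa-2,5-dienones.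

**Step 3**
Reactants: 5 (1S,5S,6R)-5-[(triethylsilyl)oxy]-5-[(trimethylsilyl)ethynyl]-7-oxabicyclo[4.1.0]hept-3-en-2-one
Product: 6 (1S,5S,6R)-3-iodo-5-[(triethylsilyl)oxy]-5-[(trimethylsilyl)ethynyl]-7-oxabicyclo[4.1.0]hept-3-en-2-one
Conditions: I2 (2 equiv), pyridine/CH2Cl2 (1:1), 0 °C → rt
Reagents that add atoms: iodine, II
Why: Johnson α-iodination (pyridine conjugate addition, enolate iodination, elimination) is selective for the only enone α-carbon, C3, and leaves the epoxide, silyl ether, silylalkyne and all stereocentres untouched.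

**Step 4**
Reactants: 7 (E)-hept-2-en-1-ol
Product: 8 (E)-1-bromohept-2-ene
Conditions: PBr3 (0.4 equiv), Et2O, 0 °C
Reagents that add atoms: phosphorus tribromide, BrP(Br)Br
Why: Bromination of the primary allylic alcohol through its phosphite ester proceeds by SN2 displacement and keeps the E-olefin.

**Step 5**
Reactants: 8 (E)-1-bromohept-2-ene
Product: 9 (R)-3-methylhept-1-ene
Conditions: MeMgBr (1.2 equiv, Et2O), CuBr·SMe2 (1 mol%), (R,R)-Taniaphos [FeC5H5(C5H3(PPh2)CH(NMe2)C6H4PPh2)] (1.2 mol%), CH2Cl2, −75 °C; fractional distillation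
Reagents that add atoms: methylmagnesium bromide, C[Mg]Br
Why: Copper-catalysed asymmetric allylic alkylation (SN2′) with a Grignard reagent delivers methyl to one face of the γ-carbon with high branched selectivity, so the methyl-bearing stereocentre of the upper chain is set by catalysis from achiral material, the ligand hand being assigned by analogy with cinnamyl bromide and its antipode giving the S-olefin.

**Step 6**
Reactants: 9 (R)-3-methylhept-1-ene; 10 acrylamide
Product: 11 (R,E)-4-methyloct-2-enamide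
Conditions: second-generation Grubbs catalyst RuCl2(=CHPh)(PCy3)(H2IMes) (5 mol%), 10 (2 equiv), CH2Cl2, 40 °C
Reagents that add atoms: none
Why: Olefin cross-metathesis between the terminal alkene and the electron-poor acrylamide gives the E-enamide under thermodynamic control without touching the allylic stereocentre.

**Step 7**
Reactants: 6 (1S,5S,6R)-3-iodo-5-[(triethylsilyl)oxy]-5-[(trimethylsilyl)ethynyl]-7-oxabicyclo[4.1.0]hept-3-en-2-one; 11 (R,E)-4-methyloct-2-enamide
Product: 12 (2E,4R)-4-methyl-N-[(1S,5S,6R)-2-oxo-5-[(triethylsilyl)oxy]-5-[(trimethylsilyl)ethynyl]-7-oxabicyclo[4.1.0]hept-3-en-3-yl]oct-2-enamide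
Conditions: CuI (20 mol%), MeNHCH2CH2NHMe (40 mol%), K2CO3 (2 equiv), toluene, 50 °C
Reagents that add atoms: none
Why: Copper-catalysed Goldberg-type N-vinylation of the primary amide by the α-iodoenone forms the enamide C–N bond at the iodine-bearing carbon, and the mild carbonate base together with silyl protection of the alkyne and the tertiary oxygen shuts off acetylide coupling and Payne rearrangement.

**Step 8**
Reactants: 12 (2E,4R)-4-methyl-N-[(1S,5S,6R)-2-oxo-5-[(triethylsilyl)oxy]-5-[(trimethylsilyl)ethynyl]-7-oxabicyclo[4.1.0]hept-3-en-3-yl]oct-2-enamide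
Product: 13 (2E,4R)-N-[(1S,5S,6R)-5-ethynyl-5-hydroxy-2-oxo-7-oxabicyclo[4.1.0]hept-3-en-3-yl]-4-methyloct-2-enamide
Conditions: Bu4NF (2.5 equiv), AcOH (2.5 equiv), THF, 0 °C → rt
Reagents that add atoms: none
Why: Fluoride-mediated desilylation cleaves both the O–SiEt3 and the alkynyl C–SiMe3 bonds, and the acetic acid buffer keeps the freed tertiary alcohol from Payne rearrangement onto the anti epoxide.

**Step 9**
Reactants: 14 glutaconaldehyde potassium salt
Product: 15 (2E,4E)-5-bromopenta-2,4-dienal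
Conditions: Ph3PBr2 (1.1 equiv), CH2Cl2, 0 °C → rt
Reagents that add atoms: triphenylphosphine dibromide, BrP(Br)(c1ccccc1)(c1ccccc1)c1ccccc1
Why: Deoxybromination of the vinylogous formate anion by the bromophosphonium reagent (addition–elimination) gives the thermodynamically preferred all-E bromodienal.

**Step 10**
Reactants: 15 (2E,4E)-5-bromopenta-2,4-dienal
Product: 16 (2E,4E)-5-bromopenta-2,4-dienoic acid
Conditions: NaClO2, NaH2PO4, 2-methylbut-2-ene, t-BuOH/H2O, 0 °C → rt
Reagents that add atoms: sodium chlorite, [Na+].[O-]Cl=O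
Why: Pinnick oxidation converts the enal to the acid without touching the bromodiene because the alkene scavenger removes hypochlorous acid.

**Step 11**
Reactants: 16 (2E,4E)-5-bromopenta-2,4-dienoic acid; 17 2-amino-3-hydroxycyclopent-2-en-1-one hydrochloride
Product: 18 (2E,4E)-5-bromo-N-(2-hydroxy-5-oxocyclopent-1-en-1-yl)penta-2,4-dienamide
Conditions: EDC·HCl (1.2 equiv), HOBt (1.2 equiv), N-methylmorpholine (2.2 equiv), DMF, 0 °C → rt
Reagents that add atoms: none
Why: Carbodiimide/HOBt amide coupling acylates the amino group of the aminocyclopentenone in preference to the enol oxygen, and any enol ester formed transfers its acyl group to nitrogen.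

**Step 12**
Reactants: 13 (2E,4R)-N-[(1S,5S,6R)-5-ethynyl-5-hydroxy-2-oxo-7-oxabicyclo[4.1.0]hept-3-en-3-yl]-4-methyloct-2-enamide; 19 tributyltin hydride; 18 (2E,4E)-5-bromo-N-(2-hydroxy-5-oxocyclopent-1-en-1-yl)penta-2,4-dienamide
Product: 21 (2E,4R)-N-[(1S,5R,6R)-5-hydroxy-5-[(1E,3E,5E)-7-[(2-hydroxy-5-oxocyclopent-1-en-1-yl)amino]-7-oxohepta-1,3,5-trien-1-yl]-2-oxo-7-oxabicyclo[4.1.0]hept-3-en-3-yl]-4-methyloct-2-enamide (target), via vinylstannane 20 (not isolated)
Conditions: 19 (1.05 equiv, slow addition), PdCl2(PPh3)2 (3 mol%), THF, 0 °C; then 18 (1.1 equiv), PdCl2(MeCN)2 (5 mol%), DMF, rt, dark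
Reagents that add atoms: none
Why: Palladium-catalysed syn-hydrostannation of the terminal alkyne places tin at the unhindered terminus to give the (E)-vinylstannane, which undergoes Stille coupling with the dienyl bromide with retention of both olefin geometries to complete the all-E triene under neutral conditions that the free epoxyquinol tolerates.

**Compound list**
1 | p-benzoquinone | O=C1C=CC(=O)C=C1 | starting material
2 | lithium (trimethylsilyl)acetylide | [Li]C#C[Si](C)(C)C | starting material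
3 | lithium 4-oxo-1-[(trimethylsilyl)ethynyl]cyclohexa-2,5-dien-1-olate | [Li+].[O-]C1(C#C[Si](C)(C)C)C=CC(=O)C=C1 | intermediate
4 | 4-[(triethylsilyl)oxy]-4-[(trimethylsilyl)ethynyl]cyclohexa-2,5-dien-1-one | O=C1C=CC(O[Si](CC)(CC)CC)(C#C[Si](C)(C)C)C=C1 | intermediate
5 | (1S,5S,6R)-5-[(triethylsilyl)oxy]-5-[(trimethylsilyl)ethynyl]-7-oxabicyclo[4.1.0]hept-3-en-2-one | C1=C[C@](O[Si](CC)(CC)CC)(C#C[Si](C)(C)C)[C@@H]2O[C@@H]2C1=O | intermediate
6 | (1S,5S,6R)-3-iodo-5-[(triethylsilyl)oxy]-5-[(trimethylsilyl)ethynyl]-7-oxabicyclo[4.1.0]hept-3-en-2-one | IC1=C[C@](O[Si](CC)(CC)CC)(C#C[Si](C)(C)C)[C@@H]2O[C@@H]2C1=O | intermediate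
7 | (E)-hept-2-en-1-ol | CCCC/C=C/CO | starting material
8 | (E)-1-bromohept-2-ene | CCCC/C=C/CBr | intermediate
9 | (R)-3-methylhept-1-ene | CCCC[C@@H](C)C=C | intermediate
10 | acrylamide | C=CC(N)=O | starting material
11 | (R,E)-4-methyloct-2-enamide | CCCC[C@@H](C)/C=C/C(N)=O | intermediate
12 | (2E,4R)-4-methyl-N-[(1S,5S,6R)-2-oxo-5-[(triethylsilyl)oxy]-5-[(trimethylsilyl)ethynyl]-7-oxabicyclo[4.1.0]hept-3-en-3-yl]oct-2-enamide | CCCC[C@@H](C)/C=C/C(=O)NC1=C[C@](O[Si](CC)(CC)CC)(C#C[Si](C)(C)C)[C@@H]2O[C@@H]2C1=O | intermediate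
13 | (2E,4R)-N-[(1S,5S,6R)-5-ethynyl-5-hydroxy-2-oxo-7-oxabicyclo[4.1.0]hept-3-en-3-yl]-4-methyloct-2-enamide | CCCC[C@@H](C)/C=C/C(=O)NC1=C[C@](O)(C#C)[C@@H]2O[C@@H]2C1=O | intermediate
14 | glutaconaldehyde potassium salt, potassium (1E,3E)-5-oxopenta-1,3-dien-1-olate | [K+].[O-]/C=C/C=C/C=O | starting material
15 | (2E,4E)-5-bromopenta-2,4-dienal | Br/C=C/C=C/C=O | intermediate
16 | (2E,4E)-5-bromopenta-2,4-dienoic acid | OC(=O)/C=C/C=C/Br | intermediate
17 | 2-amino-3-hydroxycyclopent-2-en-1-one hydrochloride | Cl.NC1=C(O)CCC1=O | starting material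
18 | (2E,4E)-5-bromo-N-(2-hydroxy-5-oxocyclopent-1-en-1-yl)penta-2,4-dienamide | Br/C=C/C=C/C(=O)NC1=C(O)CCC1=O | intermediate
19 | tributyltin hydride | CCCC[SnH](CCCC)CCCC | starting material
20 | (2E,4R)-N-[(1S,5S,6R)-5-hydroxy-2-oxo-5-[(E)-2-(tributylstannyl)ethenyl]-7-oxabicyclo[4.1.0]hept-3-en-3-yl]-4-methyloct-2-enamide | CCCC[C@@H](C)/C=C/C(=O)NC1=C[C@](O)(/C=C/[Sn](CCCC)(CCCC)CCCC)[C@@H]2O[C@@H]2C1=O | intermediate
21 | (2E,4R)-N-[(1S,5R,6R)-5-hydroxy-5-[(1E,3E,5E)-7-[(2-hydroxy-5-oxocyclopent-1-en-1-yl)amino]-7-oxohepta-1,3,5-trien-1-yl]-2-oxo-7-oxabicyclo[4.1.0]hept-3-en-3-yl]-4-methyloct-2-enamide | CCCC[C@@H](C)/C=C/C(=O)NC1=C[C@](O)(/C=C/C=C/C=C/C(=O)NC2=C(O)CCC2=O)[C@@H]2O[C@@H]2C1=O | target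

Note: the C5 descriptor changes from S (5, 6, 12, 13, 20) to R (21) only because the CIP rank of the C5 side chain falls below that of ring C4 once the alkyne or tin is replaced by the plain triene; no bond at C5 is touched after step 2. In all of them the oxygen on C5 is anti to the epoxide oxygen and the carbon chain is syn to it, as in the target.

**Totals**
Total step count: 12. Longest linear sequence: 6 steps (1, 2, 3, 7, 8, 12 from benzoquinone; equally 4, 5, 6, 7, 8, 12 from heptenol).

**Three steps most likely to fail**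

Step 2 (the proposed new desymmetrisation). Risks are slow iminium formation from the hindered dienone, poor arm selectivity and over-epoxidation. Which cinchona pseudoenantiomer gives 5 rather than its antipode is not predicted here and is read from the first run (chiral HPLC, X-ray of 6); the epiquinidine-derived amine is the switch. The fallback uses known chemistry, sets out from 4 and comes back at 5. Substrate-controlled Weitz–Scheffer epoxidation with t-BuOOH and DBU (CH2Cl2, 0 °C), which attacks 4-silyloxy enones anti to the silyloxy group, gives racemic (1S*,5S*,6R*)-5-[(triethylsilyl)oxy]-5-[(trimethylsilyl)ethynyl]-7-oxabicyclo[4.1.0]hept-3-en-2-one F1. This is resolved by preparative supercritical-fluid chromatography on an amylose tris(3,5-dimethylphenylcarbamate) phase, and the (1S,5S,6R) enantiomer is 5.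

Step 7 (copper amidation of a base-sensitive iodo epoxy-enone with a weakly nucleophilic amide). The fallback sets out from 6, with 9 supplying the acyl part, and comes back at 12. Copper-catalysed azidation of the vinyl iodide (NaN3, CuI, sodium ascorbate, MeNHCH2CH2NHMe, EtOH/H2O, rt, no carbonate base) gives (1S,5S,6R)-3-azido-5-[(triethylsilyl)oxy]-5-[(trimethylsilyl)ethynyl]-7-oxabicyclo[4.1.0]hept-3-en-2-one F2. Staudinger reduction (PMe3, THF/H2O, 0 °C) gives (1S,5S,6R)-3-amino-5-[(triethylsilyl)oxy]-5-[(trimethylsilyl)ethynyl]-7-oxabicyclo[4.1.0]hept-3-en-2-one F3. This is acylated at once, using EDC·HCl/HOAt in CH2Cl2, with (R,E)-4-methyloct-2-enoic acid F4, itself made by cross-metathesis of 9 with acrylic acid under the step 6 conditions, to give 12.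

Step 12 (telescoped hydrostannation and Stille coupling). Risks are competing palladium/tin hydride reduction of the enone or epoxy ketone, the internal stannane regioisomer, and loss of the sensitive product. The fallback sets out from 13 and 18 and comes back at 21. Sonogashira coupling (PdCl2(PPh3)2, CuI, i-Pr2NH, THF, rt) gives the dienyne (2E,4R)-N-[(1S,5S,6R)-5-hydroxy-5-[(3E,5E)-7-[(2-hydroxy-5-oxocyclopent-1-en-1-yl)amino]-7-oxohepta-3,5-dien-1-yn-1-yl]-2-oxo-7-oxabicyclo[4.1.0]hept-3-en-3-yl]-4-methyloct-2-enamide F5. Ruthenium-catalysed trans-hydrosilylation ([Cp*Ru(MeCN)3]PF6, (EtO)3SiH, CH2Cl2, 0 °C) gives the vinylsilane (2E,4R)-N-[(1S,5S,6R)-5-hydroxy-5-[(1Z,3E,5E)-7-[(2-hydroxy-5-oxocyclopent-1-en-1-yl)amino]-7-oxo-2-(triethoxysilyl)hepta-1,3,5-trien-1-yl]-2-oxo-7-oxabicyclo[4.1.0]hept-3-en-3-yl]-4-methyloct-2-enamide F6. Protodesilylation with AgF (THF/MeOH/H2O, rt, dark) proceeds with retention and gives 21.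

**Further compounds**
F1 | step 2 | racemic (1S*,5S*,6R*)-5-[(triethylsilyl)oxy]-5-[(trimethylsilyl)ethynyl]-7-oxabicyclo[4.1.0]hept-3-en-2-one | C1=C[C@](O[Si](CC)(CC)CC)(C#C[Si](C)(C)C)[C@@H]2O[C@@H]2C1=O.C1=C[C@@](O[Si](CC)(CC)CC)(C#C[Si](C)(C)C)[C@H]2O[C@H]2C1=O
F2 | step 7 | (1S,5S,6R)-3-azido-5-[(triethylsilyl)oxy]-5-[(trimethylsilyl)ethynyl]-7-oxabicyclo[4.1.0]hept-3-en-2-one | [N-]=[N+]=NC1=C[C@](O[Si](CC)(CC)CC)(C#C[Si](C)(C)C)[C@@H]2O[C@@H]2C1=O
F3 | step 7 | (1S,5S,6R)-3-amino-5-[(triethylsilyl)oxy]-5-[(trimethylsilyl)ethynyl]-7-oxabicyclo[4.1.0]hept-3-en-2-one | NC1=C[C@](O[Si](CC)(CC)CC)(C#C[Si](C)(C)C)[C@@H]2O[C@@H]2C1=O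
F4 | step 7 | (R,E)-4-methyloct-2-enoic acid | CCCC[C@@H](C)/C=C/C(O)=O
F5 | step 12 | (2E,4R)-N-[(1S,5S,6R)-5-hydroxy-5-[(3E,5E)-7-[(2-hydroxy-5-oxocyclopent-1-en-1-yl)amino]-7-oxohepta-3,5-dien-1-yn-1-yl]-2-oxo-7-oxabicyclo[4.1.0]hept-3-en-3-yl]-4-methyloct-2-enamide | CCCC[C@@H](C)/C=C/C(=O)NC1=C[C@](O)(C#C/C=C/C=C/C(=O)NC2=C(O)CCC2=O)[C@@H]2O[C@@H]2C1=O
F6 | step 12 | (2E,4R)-N-[(1S,5S,6R)-5-hydroxy-5-[(1Z,3E,5E)-7-[(2-hydroxy-5-oxocyclopent-1-en-1-yl)amino]-7-oxo-2-(triethoxysilyl)hepta-1,3,5-trien-1-yl]-2-oxo-7-oxabicyclo[4.1.0]hept-3-en-3-yl]-4-methyloct-2-enamide | CCCC[C@@H](C)/C=C/C(=O)NC1=C[C@](O)(/C=C(/C=C/C=C/C(=O)NC2=C(O)CCC2=O)[Si](OCC)(OCC)OCC)[C@@H]2O[C@@H]2C1=O
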